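## Structural features

The target is a germacranolide: a ten-membered carbocycle (C1–C10) fused across C6–C7 to a butenolide (C6–O–C12(=O)–C11=C7) whose α-carbon C11 carries the acetoxymethyl carbon C13. C4–C5 is a cis-fused trisubstituted epoxide with the methyl on C4, C8 bears a methacrylate, C10 a methyl group and C1 a free secondary hydroxyl. Of the six stereocentres, C4, C5 and C6 are contiguous, C10 and C1 are adjacent, and C8 stands alone between the sp2 carbon C7 and the C9 methylene. The configuration read from the SMILES is 1S,4R,5S,6S,8S,10R, and C3 and C6 are cis on the epoxide, which corresponds to a Z C4=C5 olefin. The fragile groups are the epoxide (acid, and transannular attack by the C1 hydroxyl), the allylic acetate on an electron-poor butenolide, the methacrylate, and C6–H, which is vinylogously acidic and sits next to the epoxide. The real difficulty is closure of the medium ring, control of C10 and C8 on that ring, and construction of the tetrasubstituted C7=C11 olefin without losing the C6 oxygen by β-elimination. The key step exploits the 1,3-relation between the C8 oxygen and the C10 methyl with the C1 oxygen next to it: this is the retron of a ten-membered C8 ketone with an E C9=C10 olefin, which an olefination between a C9 ketophosphonate and a C10 aldehyde closes. The same C8 carbonyl later leaves C7 as the only enolisable carbon of the enone, and C11–C13 is attached there.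

## Logic of the disconnections

**25 to 22.** The C1 O–Si bond, the C8 O–acyl bond and the C8–H bond are cut in turn (25 ⇒ 24 ⇒ 23 ⇒ 22). The methacrylate and the free C1 hydroxyl are the most sensitive functions and are therefore introduced last. The gain is a C8 ketone that activates C7. The demand is hydride delivery to one face of C8 and an acylation and desilylation that leave the lactone, the acetate and the epoxide alone.

**22 to 19.** The C7=C11 double bond is cut as a dehydration and the lactone O6–C12 bond as an acyl substitution (22 ⇒ 21 ⇒ 20 ⇒ 19). This turns the butenolide into an open β-hydroxy ketone with an ethyl ester. The demand is a dehydration mild enough for the epoxide and a desilylation that frees O6 and O11 but not O1.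

**19 to 18.** The C10–C14 bond is cut (19 ⇒ 18) as a conjugate methyl addition. It has to come before the butenolide exists, because an allylic acetate on an unsaturated lactone would not survive a cuprate. The demand is attack on the enone face anti to the C1 oxygen.

**18 to 14 and 16.** The C7–C11 bond is cut (18 ⇒ 17 ⇒ 14 + 16, and 16 ⇒ 15 by a C–O cut). The whole C11–C13 unit with its acetate then comes from one small keto ester. The cut is placed at the enone stage because there C9 is sp2 and C7 is the only α-methylene, and because O6 is still a silyl ether. An acyl group on O6 would be a leaving group β to the C8 carbonyl, so a tether through O6 is avoided. The demand is carbonyl addition faster than proton transfer from the keto ester.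

**14 to 13.** The C9=C10 bond is cut (14 ⇒ 13); this is the ring-opening disconnection. It reduces the ten-membered ring to a chain that carries a β-ketophosphonate and an α-silyloxy aldehyde. Both structures were checked against the target: 13 and 14 have the 1S,4R,5S,6S configuration and the cis-epoxide that 25 requires, so nothing in them needs correction. The demand is ring closure ahead of oligomerisation under a base that spares C1 and the C6 silyloxy group.

**13 to 8 and 9.** The C10 aldehyde is traced to a vinyl group (13 ⇒ 12 ⇒ 11), the O6–Si bond is cut (11 ⇒ 10), and the C6–C7 bond is cut (10 ⇒ 8 + 9). Fragment 9 supplies C7, C8, C9 and the phosphonate in one piece. The demand is addition of its terminal carbanion to the aldehyde anti to the epoxide C–O bond, which sets C6.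

**8 to 6.** The aldehyde is traced to a primary alcohol (8 ⇒ 7) and the two epoxide C–O bonds are cut (7 ⇒ 6). The gain is a Z-allylic alcohol whose epoxidation can be controlled by a chiral reagent. The demand is epoxidation of this olefin only, on the face that gives 4R,5S.

**6 to 3.** The acetate and silyl groups are exchanged (6 ⇒ 5 ⇒ 4) and the C1–C10 bond is cut (4 ⇒ 3). The vinyl group is the masked C10 aldehyde, and its addition creates C1. The demand is a catalyst-controlled vinyl transfer that tolerates the acetate.

**3 to 1.** The aldehyde is traced to the isopropylidene olefin (3 ⇒ 2 ⇒ 1). The Z C4=C5 olefin with its methyl group is then bought ready-made, and starting from the acetate 1 saves an acylation. The demand is cleavage of the electron-rich olefin in the presence of the one deactivated by the allylic acetate.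

## Other disconnections considered

**Alternative 1:** The cut is the C5–C6 bond together with the lactone O6–C12 bond. In the forward direction the open-chain iodo aldehyde A1 would be treated with CrCl2 and catalytic NiCl2. A1 carries a Z-alkenyl iodide at C5, the C6 formyl group on the C7=C11 olefin cis to a C12 methyl ester, the C8 methacrylate and the C1 silyl ether. The alkenylchromium formed at C5 would add to the aldehyde (Nozaki–Hiyama–Kishi), and the chromium alkoxide would close the butenolide to give A2. Epoxidation of C4=C5 and desilylation would finish the synthesis.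

- In its favour: both rings close in one operation, the organochromium addition is irreversible and tolerates esters, and only two steps follow the ring closure. On late-stage step economy and on tolerance of the finished ester groups it is better than the chosen plan. On the ten-membered closure it is at least its equal.
- Against it here: the cis β-formyl acrylate unit of A1 is geometrically labile and prone to cyclise to a pseudo-ester. C6 would be created during the ring closure with no adjacent controlling element. The epoxide would have to be introduced afterwards on a ring with no free hydroxyl to direct it.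
- Comparison: the chosen plan fixes C4 and C5 by reagent control and C6 by Felkin–Anh control before the ring exists, so it is the stronger on stereochemistry. The total step count would probably be similar, because C1, C8 and C10 of A1 all have to be set in the open chain.

**Alternative 2:** The cut is a retro-[3,3] shift: C8–C9 is broken and C1–C6 is formed, which contracts the ring to the cyclohexenol A3. A3 has its two alkenyl groups trans and an E enol ether. In the forward direction its potassium alkoxide (KH, 18-crown-6) would rearrange through a chair transition state by anionic oxy-Cope reaction to the dienone A4.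

- In its favour: ring expansion needs no high dilution and pays no entropic price, and on this point it is better than the chosen plan. Both olefin geometries and C8 follow from the transition state, the start is a cheap terpene, and the route to the ring is very short.
- Against it here: A4 carries only one of the six stereocentres. C1 and C10 would have to come from a regio- and face-selective hydroboration of one of two trisubstituted olefins, C4 and C5 from epoxidation of an enone olefin, and C6 from a ketone reduction, all under conformational control of a flexible ring. The stereocentre of A3 that bears the isopropenyl group also passes through epimerisable intermediates.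
- Comparison: C7 would be the only α-methylene of the C6 ketone, so regiocontrol for attaching C11 is equal to that of the chosen plan. The chosen plan sets four centres by reagent or acyclic control and only two on the ring, so it is the stronger on stereochemistry and the weaker on ring construction.

**Alternative 3:** The cut is the C3–C4 bond. In the forward direction the terminal olefin of the open-chain compound A5 would be hydroborated with 9-BBN, and the alkylborane would couple with the Z-alkenyl iodide at C4 under PdCl2(dppf) and Cs2CO3 to give the ten-membered allylic alcohol A6.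

- In its favour: the coupling retains the Z geometry, and on this it is the equal of the chosen plan, which takes the Z olefin from 1. The C1/C10 pair could be made in the open chain by a reagent-controlled crotylation, which is better than a cuprate addition on the ring. The free C6 hydroxyl of A6 could direct an epoxidation.
- Against it here: closure of a ten-membered carbocycle by this coupling has little precedent and competes with β-hydride elimination, protodeboronation and intermolecular coupling. The dithiane must be removed later in the presence of the epoxide. Once the C8 ketone is free there is no enone to make C7 the only acidic site, so C7 against C9 regiochemistry is unsolved. The face of a hydroxyl-directed epoxidation on a ten-membered ring is not assured.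
- Comparison: the ring closure is about as uncertain as in the chosen plan. The alternative needs more protecting-group operations and leaves the same C8 reduction for the end.

Key step: step 10

Assumption: ring compounds are numbered as germacranes (C1–C10 in the ring, C11–C13 in the lactone, C14 on C10). The facial sense of the amino-alcohol-catalysed alkenylzinc addition in step 2 is taken to follow that of dialkylzinc additions.

## Route

Step 1
Reactants: 1 neryl acetate
Product: 3 (2Z)-3-methyl-6-oxohex-2-en-1-yl acetate, via secondary ozonide 2 (not isolated)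
Conditions: O3 (1 equiv, indicator dye), CH2Cl2, pyridine (cat.), −78 °C; then Me2S, −78 °C → rt
Reagents that add atoms: ozone, [O-][O+]=O
Why: Ozonolysis with reductive work-up; electrophilic ozone attacks the electron-rich isopropylidene olefin much faster than the olefin deactivated by the allylic acetate, so the Z olefin and its geometry are kept.

Step 2
Reactants: 3 (2Z)-3-methyl-6-oxohex-2-en-1-yl acetate
Product: 4 (2Z,6S)-6-hydroxy-3-methylocta-2,7-dien-1-yl acetate
Conditions: (CH2=CH)2Zn (from CH2=CHMgBr and ZnCl2; 1,4-dioxane to remove MgBrCl), (+)-MIB (cat.), toluene, −20 → 0 °C; aq NH4Cl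
Reagents that add atoms: divinylzinc, C=C[Zn]C=C
Why: Amino-alcohol-catalysed enantioselective addition of an alkenylzinc to an aldehyde; the zinc aminoalkoxide of (+)-MIB should deliver the vinyl group to the Re face and set C1 as S. The acetate is inert to organozinc reagents, and any 6R material becomes a separable diastereomer after step 5.

Step 3
Reactants: 4 (2Z,6S)-6-hydroxy-3-methylocta-2,7-dien-1-yl acetate
Product: 5 (2Z,6S)-6-(tert-butyldimethylsilyloxy)-3-methylocta-2,7-dien-1-yl acetate
Conditions: TBSCl, imidazole, DMF, rt
Reagents that add atoms: tert-butyldimethylsilyl chloride, CC(C)(C)[Si](C)(C)Cl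
Why: Imidazole-promoted silylation of a secondary alcohol; the TBS ether is chosen to outlast the triethylsilyl ether introduced at C6 later.

Step 4
Reactants: 5 (2Z,6S)-6-(tert-butyldimethylsilyloxy)-3-methylocta-2,7-dien-1-yl acetate
Product: 6 (2Z,6S)-6-(tert-butyldimethylsilyloxy)-3-methylocta-2,7-dien-1-ol
Conditions: K2CO3, MeOH, 0 °C → rt
Reagents that add atoms: none
Why: Base-catalysed transesterification of the acetate with methanol; the secondary TBS ether is stable to carbonate in methanol.

Step 5
Reactants: 6 (2Z,6S)-6-(tert-butyldimethylsilyloxy)-3-methylocta-2,7-dien-1-ol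
Product: 7 [(2S,3R)-3-[(3S)-3-(tert-butyldimethylsilyloxy)pent-4-en-1-yl]-3-methyloxiran-2-yl]methanol
Conditions: Ti(OiPr)4, L-(+)-diethyl tartrate, tBuOOH, 4 Å MS, CH2Cl2, −20 °C
Reagents that add atoms: tert-butyl hydroperoxide, CC(C)(C)OO
Why: Sharpless asymmetric epoxidation; the L-(+)-tartrate complex delivers oxygen to the face of the Z-allylic alcohol that gives the (2S,3R)-epoxy alcohol, which sets C4 as R and C5 as S with C3 and C6 cis. Delivery through the titanium alkoxide confines the reaction to the allylic alcohol, so the vinyl group stays.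

Step 6
Reactants: 7 [(2S,3R)-3-[(3S)-3-(tert-butyldimethylsilyloxy)pent-4-en-1-yl]-3-methyloxiran-2-yl]methanol
Product: 8 (2R,3R)-3-[(3S)-3-(tert-butyldimethylsilyloxy)pent-4-en-1-yl]-3-methyloxirane-2-carbaldehyde
Conditions: Dess–Martin periodinane, NaHCO3, CH2Cl2, 0 °C → rt
Reagents that add atoms: none
Why: Buffered Dess–Martin oxidation of a primary epoxy alcohol; the conditions are neutral, so the epoxide and the silyl ether survive, and the aldehyde is used without storage.

Step 7
Reactants: 8 (2R,3R)-3-[(3S)-3-(tert-butyldimethylsilyloxy)pent-4-en-1-yl]-3-methyloxirane-2-carbaldehyde; 9 dimethyl (2-oxopropyl)phosphonate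
Product: 10 dimethyl [(4S)-4-hydroxy-4-[(2S,3R)-3-[(3S)-3-(tert-butyldimethylsilyloxy)pent-4-en-1-yl]-3-methyloxiran-2-yl]-2-oxobutyl]phosphonate
Conditions: 9, LiN(iPr)2 (2.1 equiv), THF, −78 → 0 °C; then 8, −78 °C; aq NH4Cl, −78 °C
Reagents that add atoms: none
Why: Aldol addition of the β-ketophosphonate dianion, which reacts at its terminal, more basic carbanion and so forms C6–C7. Felkin–Anh addition anti to the epoxide C–O bond, which is pronounced for cis-epoxy aldehydes, should give the 6S carbinol, and the cold quench avoids epoxide migration.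

Step 8
Reactants: 10 dimethyl [(4S)-4-hydroxy-4-[(2S,3R)-3-[(3S)-3-(tert-butyldimethylsilyloxy)pent-4-en-1-yl]-3-methyloxiran-2-yl]-2-oxobutyl]phosphonate
Product: 11 dimethyl [(4S)-4-[(2S,3R)-3-[(3S)-3-(tert-butyldimethylsilyloxy)pent-4-en-1-yl]-3-methyloxiran-2-yl]-2-oxo-4-(triethylsilyloxy)butyl]phosphonate
Conditions: TESCl, imidazole, DMAP (cat.), CH2Cl2, 0 °C
Reagents that add atoms: chlorotriethylsilane, CC[Si](Cl)(CC)CC
Why: Silylation under a base too weak to enolise the ketophosphonate. The triethylsilyl ether can be removed before the TBS ether and keeps the C6 oxygen from adding across the ring to the enone made in step 10.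

Step 9
Reactants: 11 dimethyl [(4S)-4-[(2S,3R)-3-[(3S)-3-(tert-butyldimethylsilyloxy)pent-4-en-1-yl]-3-methyloxiran-2-yl]-2-oxo-4-(triethylsilyloxy)butyl]phosphonate
Product: 13 dimethyl [(4S)-4-[(2S,3R)-3-[(3S)-3-(tert-butyldimethylsilyloxy)-4-oxobutyl]-3-methyloxiran-2-yl]-2-oxo-4-(triethylsilyloxy)butyl]phosphonate, via secondary ozonide 12 (not isolated)
Conditions: O3, CH2Cl2, −78 °C; then PPh3, −78 °C → rt
Reagents that add atoms: ozone, [O-][O+]=O
Why: Ozonolysis of the only olefin with a neutral reductive work-up, which keeps the α-silyloxy aldehyde configurationally intact; the crude aldehyde goes directly into step 10.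

Step 10
Reactants: 13 dimethyl [(4S)-4-[(2S,3R)-3-[(3S)-3-(tert-butyldimethylsilyloxy)-4-oxobutyl]-3-methyloxiran-2-yl]-2-oxo-4-(triethylsilyloxy)butyl]phosphonate
Product: 14 (1S,4R,5S,6S,9E)-1-(tert-butyldimethylsilyloxy)-4,5-epoxy-4-methyl-6-(triethylsilyloxy)cyclodec-9-en-8-one
Conditions: LiCl (10 equiv), iPr2NEt (5 equiv), MeCN, rt, slow addition of 13 (final 1 mM)
Reagents that add atoms: none
Why: LiCl coordinates the β-ketophosphonate so that iPr2NEt is basic enough to form the chelated lithium phosphonoenolate at C9, the only carbon acid of 13 that this base can ionise. The C9 anion adds to the C10 aldehyde, the β-oxidophosphonate closes to an oxaphosphetane, and syn loss of lithium dimethyl phosphate gives the C9=C10 bond; the closest known reaction type is the intramolecular Horner–Wadsworth–Emmons macrocyclisation of ω-formyl β-ketophosphonates under Masamune–Roush conditions. The ten-membered ring closes in the addition step as a 10-exo-trig attack of C9 on the aldehyde carbon, and the cis-epoxide, which holds C3 and C6 on one side, folds the chain so that the two ends can meet. No stereocentre is formed; the E geometry follows from reversible addition of the stabilised phosphonate and collapse through the less strained trans-oxaphosphetane. Ring closure has to win over intermolecular olefination, which slow addition into a dilute LiCl solution secures. The C1 centre next to the aldehyde must not epimerise and the C6 silyloxy group must not be lost by β-elimination; the weak amine base, which ionises neither C7 nor the aldehyde α-position at a useful rate, secures both. The triethylsilyl ether keeps the C6 oxygen from adding across the ring to the new enone.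

Step 11
Reactants: 15 ethyl 3-bromo-2-oxopropanoate
Product: 16 ethyl 3-acetoxy-2-oxopropanoate
Conditions: KOAc, DMF, 0 °C → rt
Reagents that add atoms: potassium acetate, CC(=O)[O-].[K+]
Why: SN2 displacement of an α-bromo ketone by acetate, which is fast because of the adjacent carbonyl group; the product is distilled and used fresh.

Step 12
Reactants: 14 (1S,4R,5S,6S,9E)-1-(tert-butyldimethylsilyloxy)-4,5-epoxy-4-methyl-6-(triethylsilyloxy)cyclodec-9-en-8-one; 16 ethyl 3-acetoxy-2-oxopropanoate
Product: 18 ethyl 3-acetoxy-2-[(1S,4R,5S,6S,9E)-1-(tert-butyldimethylsilyloxy)-4,5-epoxy-4-methyl-8-oxo-6-(triethylsilyloxy)cyclodec-9-en-7-yl]-2-(trimethylsilyloxy)propanoate (epimers at C7 and C11), via lithium aldolate 17 (not isolated)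
Conditions: LiN(iPr)2, THF, −78 °C; 16, −78 °C; then Me3SiCl, Et3N, −78 → −30 °C
Reagents that add atoms: chlorotrimethylsilane, C[Si](C)(C)Cl
Why: Kinetic deprotonation of the enone can only occur at the α'-methylene C7, because C9 is sp2, and the cross-conjugated lithium dienolate adds to the very electrophilic ketone carbonyl of the α-keto ester (aldol addition to a pyruvate-type acceptor). The C6 silyloxy group is a poor leaving group at −78 °C, and silylation of the aldolate blocks retro-aldol cleavage. The new centres at C7 and C11 need no control because both become sp2 in step 15.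

Step 13
Reactants: 18 ethyl 3-acetoxy-2-[(1S,4R,5S,6S,9E)-1-(tert-butyldimethylsilyloxy)-4,5-epoxy-4-methyl-8-oxo-6-(triethylsilyloxy)cyclodec-9-en-7-yl]-2-(trimethylsilyloxy)propanoate
Product: 19 ethyl 3-acetoxy-2-[(1S,4R,5S,6S,10R)-1-(tert-butyldimethylsilyloxy)-4,5-epoxy-4,10-dimethyl-8-oxo-6-(triethylsilyloxy)cyclodecan-7-yl]-2-(trimethylsilyloxy)propanoate (epimers at C7 and C11)
Conditions: Me2CuLi (from MeLi and CuI), Et2O, −78 °C; aq NH4Cl/NH3
Reagents that add atoms: lithium dimethylcuprate, [Li+].C[Cu-]C
Why: Conjugate addition of the Gilman reagent to the E-enone. The C1–O bond is expected to lie perpendicular to the enone π system with the bulky silyloxy group screening that face (Felkin–Anh-type arrangement, as in acyclic γ-silyloxy enones), so methyl should enter C10 anti to the C1 oxygen from the periphery of the ring and give the 10R centre. Esters, silyl ethers and the trisubstituted epoxide are inert to Me2CuLi at −78 °C.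

Step 14
Reactants: 19 ethyl 3-acetoxy-2-[(1S,4R,5S,6S,10R)-1-(tert-butyldimethylsilyloxy)-4,5-epoxy-4,10-dimethyl-8-oxo-6-(triethylsilyloxy)cyclodecan-7-yl]-2-(trimethylsilyloxy)propanoate
Product: 21 (1S,4R,5S,6S,10R)-13-acetoxy-1-(tert-butyldimethylsilyloxy)-4,5-epoxy-11-hydroxy-8-oxogermacrano-6,12-lactone (epimers at C7 and C11), via dihydroxy ester 20 (not isolated)
Conditions: HF·pyridine, pyridine, THF, 0 °C
Reagents that add atoms: none
Why: Buffered fluoride cleaves the secondary triethylsilyl and the tertiary trimethylsilyl ether but leaves the hindered secondary TBS ether. The freed C6 hydroxyl then closes the five-membered lactone on the activated α-hydroxy ester by acyl substitution (5-exo-trig) with loss of ethanol. The medium is weakly acidic, so the β-hydroxy ketone does not undergo retro-aldol cleavage.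

Step 15
Reactants: 21 (1S,4R,5S,6S,10R)-13-acetoxy-1-(tert-butyldimethylsilyloxy)-4,5-epoxy-11-hydroxy-8-oxogermacrano-6,12-lactone
Product: 22 (1S,4R,5S,6S,10R)-13-acetoxy-1-(tert-butyldimethylsilyloxy)-4,5-epoxy-8-oxogermacr-7(11)-eno-6,12-lactone
Conditions: Martin sulfurane, Ph2S[OC(CF3)2Ph]2, CH2Cl2, 0 °C → rt
Reagents that add atoms: none
Why: Dehydration of a tertiary alcohol through its alkoxysulfurane; the hydrogen removed is the acidic C7–H next to the C8 ketone, so the tetrasubstituted olefin conjugated with both carbonyls forms from every C7/C11 epimer. The neutral conditions spare the epoxide and the base-sensitive γ-position of the butenolide.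

Step 16
Reactants: 22 (1S,4R,5S,6S,10R)-13-acetoxy-1-(tert-butyldimethylsilyloxy)-4,5-epoxy-8-oxogermacr-7(11)-eno-6,12-lactone
Product: 23 (1S,4R,5S,6S,8S,10R)-13-acetoxy-1-(tert-butyldimethylsilyloxy)-4,5-epoxy-8-hydroxygermacr-7(11)-eno-6,12-lactone
Conditions: NaBH4, CeCl3·7H2O, MeOH, −78 °C
Reagents that add atoms: none
Why: Luche 1,2-reduction; the cerium-activated borohydride attacks the C8 ketone faster than it adds in conjugate fashion or touches the lactone and the acetate. The ring chain leaves the plane of the keto-butenolide at C6 on the face of C5 and screens that face of C8, so hydride should enter cis to H6 and give the 8S alcohol.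

Step 17
Reactants: 23 (1S,4R,5S,6S,8S,10R)-13-acetoxy-1-(tert-butyldimethylsilyloxy)-4,5-epoxy-8-hydroxygermacr-7(11)-eno-6,12-lactone
Product: 24 (1S,4R,5S,6S,8S,10R)-13-acetoxy-1-(tert-butyldimethylsilyloxy)-4,5-epoxy-8-(methacryloyloxy)germacr-7(11)-eno-6,12-lactone
Conditions: methacrylic anhydride, Et3N, DMAP (cat.), CH2Cl2, 0 °C
Reagents that add atoms: methacrylic anhydride, C=C(C)C(=O)OC(=O)C(C)=C
Why: DMAP-catalysed acylation of the only free hydroxyl. The low temperature and the absence of alkoxide keep the lactone from moving to O8.

Step 18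
Reactants: 24 (1S,4R,5S,6S,8S,10R)-13-acetoxy-1-(tert-butyldimethylsilyloxy)-4,5-epoxy-8-(methacryloyloxy)germacr-7(11)-eno-6,12-lactone
Product: 25 (1S,4R,5S,6S,8S,10R)-13-acetoxy-4,5-epoxy-1-hydroxy-8-(methacryloyloxy)germacr-7(11)-eno-6,12-lactone (CNP0119405.1)
Conditions: HF·pyridine, pyridine, THF, 0 °C → rt
Reagents that add atoms: none
Why: Fluoride-mediated cleavage of the TBS ether. The excess pyridine buffers the medium so that the esters and the butenolide are not touched and the freed C1 hydroxyl is not driven to open the epoxide across the ring.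

## Compound list

1 | neryl acetate, (2Z)-3,7-dimethylocta-2,6-dien-1-yl acetate | CC(C)=CCC/C(C)=C\COC(C)=O | starting material
2 | secondary ozonide of 1 at the 6,7-olefin, 3,3-dimethyl-5-[(3Z)-5-acetoxy-3-methylpent-3-en-1-yl]-1,2,4-trioxolane | CC1(C)OOC(CC/C(C)=C\COC(C)=O)O1 | intermediate (not isolated)
3 | (2Z)-3-methyl-6-oxohex-2-en-1-yl acetate | O=CCC/C(C)=C\COC(C)=O | intermediate
4 | (2Z,6S)-6-hydroxy-3-methylocta-2,7-dien-1-yl acetate | C=C[C@@H](O)CC/C(C)=C\COC(C)=O | intermediate
5 | (2Z,6S)-6-(tert-butyldimethylsilyloxy)-3-methylocta-2,7-dien-1-yl acetate | C=C[C@@H](O[Si](C)(C)C(C)(C)C)CC/C(C)=C\COC(C)=O | intermediate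
6 | (2Z,6S)-6-(tert-butyldimethylsilyloxy)-3-methylocta-2,7-dien-1-ol | C=C[C@@H](O[Si](C)(C)C(C)(C)C)CC/C(C)=C\CO | intermediate
7 | [(2S,3R)-3-[(3S)-3-(tert-butyldimethylsilyloxy)pent-4-en-1-yl]-3-methyloxiran-2-yl]methanol | C=C[C@@H](O[Si](C)(C)C(C)(C)C)CC[C@@]1(C)O[C@H]1CO | intermediate
8 | (2R,3R)-3-[(3S)-3-(tert-butyldimethylsilyloxy)pent-4-en-1-yl]-3-methyloxirane-2-carbaldehyde | C=C[C@@H](O[Si](C)(C)C(C)(C)C)CC[C@@]1(C)O[C@H]1C=O | intermediate
9 | dimethyl (2-oxopropyl)phosphonate | COP(=O)(OC)CC(C)=O | starting material
10 | dimethyl [(4S)-4-hydroxy-4-[(2S,3R)-3-[(3S)-3-(tert-butyldimethylsilyloxy)pent-4-en-1-yl]-3-methyloxiran-2-yl]-2-oxobutyl]phosphonate | COP(=O)(OC)CC(=O)C[C@H](O)[C@@H]1O[C@]1(C)CC[C@H](O[Si](C)(C)C(C)(C)C)C=C | intermediate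
11 | dimethyl [(4S)-4-[(2S,3R)-3-[(3S)-3-(tert-butyldimethylsilyloxy)pent-4-en-1-yl]-3-methyloxiran-2-yl]-2-oxo-4-(triethylsilyloxy)butyl]phosphonate | COP(=O)(OC)CC(=O)C[C@H](O[Si](CC)(CC)CC)[C@@H]1O[C@]1(C)CC[C@H](O[Si](C)(C)C(C)(C)C)C=C | intermediate
12 | secondary ozonide of 11 at the vinyl group (3-substituted 1,2,4-trioxolane) | COP(=O)(OC)CC(=O)C[C@H](O[Si](CC)(CC)CC)[C@@H]1O[C@]1(C)CC[C@H](O[Si](C)(C)C(C)(C)C)C1OCOO1 | intermediate (not isolated)
13 | dimethyl [(4S)-4-[(2S,3R)-3-[(3S)-3-(tert-butyldimethylsilyloxy)-4-oxobutyl]-3-methyloxiran-2-yl]-2-oxo-4-(triethylsilyloxy)butyl]phosphonate | COP(=O)(OC)CC(=O)C[C@H](O[Si](CC)(CC)CC)[C@@H]1O[C@]1(C)CC[C@H](O[Si](C)(C)C(C)(C)C)C=O | intermediate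
14 | (1S,4R,5S,6S,9E)-1-(tert-butyldimethylsilyloxy)-4,5-epoxy-4-methyl-6-(triethylsilyloxy)cyclodec-9-en-8-one | O=C1/C=C/[C@@H](O[Si](C)(C)C(C)(C)C)CC[C@@]2(C)O[C@H]2[C@@H](O[Si](CC)(CC)CC)C1 | intermediate
15 | ethyl 3-bromo-2-oxopropanoate (ethyl bromopyruvate) | CCOC(=O)C(=O)CBr | starting material
16 | ethyl 3-acetoxy-2-oxopropanoate | CCOC(=O)C(=O)COC(C)=O | intermediate
17 | lithium alkoxide of the C7 aldol adduct of 14 and 16 (epimers at C7 and C11) | O=C1/C=C/[C@@H](O[Si](C)(C)C(C)(C)C)CC[C@@]2(C)O[C@H]2[C@@H](O[Si](CC)(CC)CC)C1C([O-])(COC(C)=O)C(=O)OCC.[Li+] | intermediate (not isolated)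
18 | ethyl 3-acetoxy-2-[(1S,4R,5S,6S,9E)-1-(tert-butyldimethylsilyloxy)-4,5-epoxy-4-methyl-8-oxo-6-(triethylsilyloxy)cyclodec-9-en-7-yl]-2-(trimethylsilyloxy)propanoate (epimers at C7 and C11) | O=C1/C=C/[C@@H](O[Si](C)(C)C(C)(C)C)CC[C@@]2(C)O[C@H]2[C@@H](O[Si](CC)(CC)CC)C1C(O[Si](C)(C)C)(COC(C)=O)C(=O)OCC | intermediate
19 | ethyl 3-acetoxy-2-[(1S,4R,5S,6S,10R)-1-(tert-butyldimethylsilyloxy)-4,5-epoxy-4,10-dimethyl-8-oxo-6-(triethylsilyloxy)cyclodecan-7-yl]-2-(trimethylsilyloxy)propanoate (epimers at C7 and C11) | O=C1C[C@@H](C)[C@@H](O[Si](C)(C)C(C)(C)C)CC[C@@]2(C)O[C@H]2[C@@H](O[Si](CC)(CC)CC)C1C(O[Si](C)(C)C)(COC(C)=O)C(=O)OCC | intermediate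
20 | ethyl 3-acetoxy-2-hydroxy-2-[(1S,4R,5S,6S,10R)-1-(tert-butyldimethylsilyloxy)-4,5-epoxy-6-hydroxy-4,10-dimethyl-8-oxocyclodecan-7-yl]propanoate (epimers at C7 and C11) | O=C1C[C@@H](C)[C@@H](O[Si](C)(C)C(C)(C)C)CC[C@@]2(C)O[C@H]2[C@@H](O)C1C(O)(COC(C)=O)C(=O)OCC | intermediate (not isolated)
21 | (1S,4R,5S,6S,10R)-13-acetoxy-1-(tert-butyldimethylsilyloxy)-4,5-epoxy-11-hydroxy-8-oxogermacrano-6,12-lactone (epimers at C7 and C11) | O=C1C[C@@H](C)[C@@H](O[Si](C)(C)C(C)(C)C)CC[C@@]2(C)O[C@H]2[C@H]2OC(=O)C(O)(COC(C)=O)C12 | intermediate
22 | (1S,4R,5S,6S,10R)-13-acetoxy-1-(tert-butyldimethylsilyloxy)-4,5-epoxy-8-oxogermacr-7(11)-eno-6,12-lactone | O=C1C[C@@H](C)[C@@H](O[Si](C)(C)C(C)(C)C)CC[C@@]2(C)O[C@H]2[C@H]2OC(=O)C(COC(C)=O)=C12 | intermediate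
23 | (1S,4R,5S,6S,8S,10R)-13-acetoxy-1-(tert-butyldimethylsilyloxy)-4,5-epoxy-8-hydroxygermacr-7(11)-eno-6,12-lactone | O[C@H]1C[C@@H](C)[C@@H](O[Si](C)(C)C(C)(C)C)CC[C@@]2(C)O[C@H]2[C@H]2OC(=O)C(COC(C)=O)=C12 | intermediate
24 | (1S,4R,5S,6S,8S,10R)-13-acetoxy-1-(tert-butyldimethylsilyloxy)-4,5-epoxy-8-(methacryloyloxy)germacr-7(11)-eno-6,12-lactone | C=C(C)C(=O)O[C@H]1C[C@@H](C)[C@@H](O[Si](C)(C)C(C)(C)C)CC[C@@]2(C)O[C@H]2[C@H]2OC(=O)C(COC(C)=O)=C12 | intermediate
25 | (1S,4R,5S,6S,8S,10R)-13-acetoxy-4,5-epoxy-1-hydroxy-8-(methacryloyloxy)germacr-7(11)-eno-6,12-lactone (CNP0119405.1) | C=C(C)C(=O)O[C@H]1C[C@@H](C)[C@@H](O)CC[C@@]2(C)O[C@H]2[C@H]2OC(=O)C(COC(C)=O)=C12 | target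

## Step count and least certain steps

Total step count: 18. Longest linear sequence: 17 steps (steps 1–10 and 12–18, from 1 to 25); step 11 is a one-step side branch.

**Step 10 (key step).** The most likely failure is intermolecular olefination, which gives cyclic dimers and oligomers, because the ten-membered transition state is strained and entropically costly. Slower risks are epimerisation at C1 in the free aldehyde and closure to the Z-enone. The fallback closes the same C9=C10 bond by ring-closing metathesis. It sets out from 11: a Horner–Wadsworth–Emmons reaction with aqueous formaldehyde and K2CO3 would give the vinyl ketone (5S)-5-[(2S,3R)-3-[(3S)-3-(tert-butyldimethylsilyloxy)pent-4-en-1-yl]-3-methyloxiran-2-yl]-5-(triethylsilyloxy)pent-1-en-3-one F1. The second-generation Grubbs catalyst, RuCl2(=CHPh)(PCy3)(H2IMes), in dilute toluene would then join the two terminal olefins with loss of ethene. The route is rejoined at 14.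

**Step 12.** The most likely failure is proton transfer from the acidic methylene of 16 to the lithium dienolate, which returns 14. Acetyl migration onto the new alkoxide before silylation is a second risk. The fallback replaces the basic enolate by a neutral enol silane. It sets out from 14: LiN(iPr)2 and Me3SiCl would give the cross-conjugated silyl dienol ether (1S,4R,5S,6S,9E)-1-(tert-butyldimethylsilyloxy)-4,5-epoxy-4-methyl-6-(triethylsilyloxy)-8-(trimethylsilyloxy)cyclodeca-7,9-diene F2. This would add to 16 under catalysis by Cu(OTf)2 with a bis(oxazoline) ligand (Mukaiyama aldol addition with silyl transfer). The route is rejoined at 18.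

**Step 13.** The most likely failure is poor or reversed facial selectivity at C10. On a ten-membered ring the conformer that reacts may place the silyloxy group in the plane of the enone instead of perpendicular to it, and the C7 epimers of 18 may not behave alike. The fallback reverses which group is delivered to C10. It sets out from 18: the cuprate addition is run with Me3SiCl so that the enolate is trapped as the trimethylsilyl enol ether F3. Pd(OAc)2 (Saegusa–Ito oxidation) would convert it into the 10-methyl-9-en-8-one F4. The hydride reagent [(Ph3P)CuH]6 would then add hydrogen to C10 from the face that the methyl group had taken, which leaves the methyl group on the other face. The route is rejoined at 19.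

**Step 16.** The most likely failure is hydride delivery to the wrong face of C8, since the argument rests on one ring conformer. Conjugate reduction of the doubly activated olefin and migration of the lactone to O8 are lesser risks. The fallback sets out from 22: if the reduction gives mainly the 8R alcohol, (1S,4R,5S,6S,8R,10R)-13-acetoxy-1-(tert-butyldimethylsilyloxy)-4,5-epoxy-8-hydroxygermacr-7(11)-eno-6,12-lactone F5, a Mitsunobu esterification with methacrylic acid, PPh3 and diisopropyl azodicarboxylate would invert C8 and install the ester in one operation. The route is rejoined at 24.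

## Further compounds

F1 | step 10 | (5S)-5-[(2S,3R)-3-[(3S)-3-(tert-butyldimethylsilyloxy)pent-4-en-1-yl]-3-methyloxiran-2-yl]-5-(triethylsilyloxy)pent-1-en-3-one | C=CC(=O)C[C@H](O[Si](CC)(CC)CC)[C@@H]1O[C@]1(C)CC[C@H](O[Si](C)(C)C(C)(C)C)C=C
F2 | step 12 | (1S,4R,5S,6S,9E)-1-(tert-butyldimethylsilyloxy)-4,5-epoxy-4-methyl-6-(triethylsilyloxy)-8-(trimethylsilyloxy)cyclodeca-7,9-diene | C[Si](C)(C)OC1/C=C/[C@@H](O[Si](C)(C)C(C)(C)C)CC[C@@]2(C)O[C@H]2[C@@H](O[Si](CC)(CC)CC)C=1
F3 | step 13 | trimethylsilyl enol ether (C8=C9) of the cuprate adduct of 18, C10 configuration not controlled | C[Si](C)(C)OC1=CC(C)[C@@H](O[Si](C)(C)C(C)(C)C)CC[C@@]2(C)O[C@H]2[C@@H](O[Si](CC)(CC)CC)C1C(O[Si](C)(C)C)(COC(C)=O)C(=O)OCC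
F4 | step 13 | 10-methyl analogue of 18 with the C9=C10 olefin, ethyl 3-acetoxy-2-[(1S,4R,5S,6S,9E)-1-(tert-butyldimethylsilyloxy)-4,5-epoxy-4,10-dimethyl-8-oxo-6-(triethylsilyloxy)cyclodec-9-en-7-yl]-2-(trimethylsilyloxy)propanoate | O=C1/C=C(\C)[C@@H](O[Si](C)(C)C(C)(C)C)CC[C@@]2(C)O[C@H]2[C@@H](O[Si](CC)(CC)CC)C1C(O[Si](C)(C)C)(COC(C)=O)C(=O)OCC
F5 | step 16 | (1S,4R,5S,6S,8R,10R)-13-acetoxy-1-(tert-butyldimethylsilyloxy)-4,5-epoxy-8-hydroxygermacr-7(11)-eno-6,12-lactone | O[C@@H]1C[C@@H](C)[C@@H](O[Si](C)(C)C(C)(C)C)CC[C@@]2(C)O[C@H]2[C@H]2OC(=O)C(COC(C)=O)=C12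
A1 | alternative 1 | open-chain iodo aldehyde: Z-alkenyl iodide at C5, C6 formyl group cis to the C12 methyl ester on C7=C11, C8 methacrylate, C1 TBS ether | I/C=C(/C)CC[C@H](O[Si](C)(C)C(C)(C)C)[C@H](C)C[C@H](OC(=O)C(C)=C)/C(C=O)=C(\COC(C)=O)C(=O)OC
A2 | alternative 1 | Z-4,5-ene butenolide with C8 methacrylate and C1 TBS ether | C=C(C)C(=O)O[C@H]1C[C@@H](C)[C@@H](O[Si](C)(C)C(C)(C)C)CC/C(C)=C\[C@H]2OC(=O)C(COC(C)=O)=C12
A3 | alternative 2 | (1S,6S)-1-[(E)-2-(4-methoxybenzyloxy)ethenyl]-3-methyl-6-(prop-1-en-2-yl)cyclohex-2-en-1-ol | COc1ccc(CO/C=C/[C@]2(O)C=C(C)CC[C@H]2C(C)=C)cc1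
A4 | alternative 2 | (1(10)E,4Z,8S)-8-(4-methoxybenzyloxy)-4,10-dimethylcyclodeca-1(10),4-dien-6-one (germacrane numbering) | COc1ccc(CO[C@H]2C/C(C)=C/CC/C(C)=C\C(=O)C2)cc1
A5 | alternative 3 | open-chain coupling precursor: terminal C2=C3 olefin, C1 TBS ether, C10 methyl, C8 1,3-dithiane, C6 hydroxyl, Z-alkenyl iodide at C4 | C=C[C@H](O[Si](C)(C)C(C)(C)C)[C@H](C)CC1(SCCCS1)C[C@H](O)/C=C(/C)I
A6 | alternative 3 | ten-membered Z-allylic alcohol with C8 1,3-dithiane and C1 TBS ether | C1CSC2(SC1)C[C@@H](C)[C@@H](O[Si](C)(C)C(C)(C)C)CC/C(C)=C\[C@@H](O)C2
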